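## Analysis of the target

Positions are numbered biogenetically: C1–C10 for the decalin and C11 for the benzylic carbon. The target is a trans-fused decalin (ring A: C1–C5 and C10; ring B: C5–C10) with an exocyclic methylene on C4, an angular methyl on C10, a quaternary C9 bearing a methyl and the C11 methylene, and a secondary methyl on C8. C11 is bonded to the arene ortho to the hydroxyl of a methyl 4-hydroxybenzoate unit. The four stereocentres C5, C10, C9 and C8 are contiguous: the three methyls on C8, C9 and C10 lie on one face (β), while H-5 and C11 lie on the other, which corresponds to (1R,2S,4aS,8aS) in naphthalene numbering. C9 and C10 are vicinal quaternary carbons, and in a chair–chair decalin the C8 and C10 methyls are syn-axial, so ring B is severely congested. C11 is neopentylic, so its bond to the arene has to come from addition to a C11 carbonyl and not from a displacement. The sensitive groups are the 1,1-disubstituted C4 alkene (acid could trigger isomerisation or a cationic shift cascade with capture by the ortho phenol), the methyl ester and the phenol. The strategy rests on ring B: the syn methyl triad on C8/C9/C10 with C11 anti to the C10 methyl is the substitution pattern of an endo cycloadduct of an (E)-α-methyl enal across a C10=C5–C6=C7 diene that is already part of ring A.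

## Retrosynthetic reasoning

The phenol of 18 is unmasked last from its methoxymethyl ether 17. Cutting the O–CH2OMe bond at the end keeps the phenol inert through the organometallic, radical and olefination steps. The forward step has to be free of Brønsted acid because the C4 methylene is already present.

The C4=CH2 bond of 17 is cut back to the C4 ketone 16. The alkene is the most fragile group of the target, so it is installed after all hydrogenation and radical chemistry. The forward methylenation must be non-basic, because C5 is now α to the carbonyl and the ring fusion could epimerise.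

Ketone 16 is traced through alcohol 15 to silyl ether 14. The C4 oxygen is not a detour: it is the relic of the only stereocentre that is bought with a chiral reagent, and it is erased once it has done its work.

The C11–H bond of 14 is traced to the C11–O bond of xanthate 13 and carbinol 12. A radical deoxygenation is chosen because C11 is neopentylic and benzylic: a cation there would invite a 1,2-shift from quaternary C9, whereas a benzylic radical is configurationally and constitutionally harmless.

The C5–H and C6–H bonds of 12 are cut back to the C5=C6 alkene of 11. The C11 hydroxyl sits on the α-face directly under C5, so it can hold a cationic iridium catalyst there and deliver hydrogen anti to the C10 methyl, which sets the trans ring fusion.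

The C11–aryl bond of 11 is cut to aldehyde 7 and arylmagnesium reagent 10, made from iodide 9 and thus from phenol 8. This is the only practical way to join the arene to a neopentyl carbon, and the aldehyde cannot enolise because C9 is quaternary.

Ring B of 7 is opened across C7–C8 and C9–C10 to diene 5 and enal 6. This single cut removes one ring, two skeletal bonds and three stereocentres, including the vicinal quaternary pair, and leaves a diene whose only stereocentre (C4) controls the face of attack. The forward cycloaddition has to be regioselective (C7 to the β-carbon C8), endo for the formyl group and anti to the C4 silyloxy group.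

Diene 5 is cut at the vinyl–ring bond to alkenyl iodide 4, which comes from carbinol 3, iodoenone 2 and enone 1. The iodine serves twice: it is the handle for the palladium-catalysed vinylation, and it makes the two flanks of the ketone sterically distinct so that a catalytic asymmetric reduction sets C4.

## Alternatives that were turned down

Alternative 1: The C8–C9 bond is cut sigmatropically. Acid A2 (ring-B cyclohexene with C6=C7, C9 carboxyl, C4 as dioxolane) is traced to δ-lactone A1, in which C11 is the acyl carbon, the ring oxygen sits on C6 and C6 carries a (Z)-propenyl group. In the forward step the silyl ketene acetal of A1 rearranges through a boat [3,3] transition state: C8–C9 forms, C6–O breaks and the lactone contracts to carbocyclic ring B. In its favour, the step is intramolecular, so quaternary C9 is made next to quaternary C10 without an entropic penalty, and chirality is relayed reliably from C6 to C8 and C9. C5 is also already in place, so no late hydrogenation has to set the ring fusion; on that point it is stronger than the chosen route. Against it, A1 already needs three stereocentres (C5, C6 and the quaternary C10) and a Z-alkene, each made separately, so the lactone is expensive. In the boat the (Z)-methyl is forced into the inside position against C10 and its substituents, and any leakage to a chair or any E-alkene gives the C8 epimer. A2 also still needs redox adjustment of the acid to an aldehyde and reduction of C6=C7. The chosen route reaches the equivalent ring-B aldehyde 7 in five steps with three centres controlled by one catalytic reduction.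

Alternative 2: Both rings are cut at C4–C5 and C9–C10, leading to the acyclic dienyne benzyl ether A3. In the forward step a carbophilic Lewis acid activates the terminal alkyne, the C5=C10 alkene attacks C4, the C8=C9 alkene attacks C10, and the C8 cation is reduced by a 1,5-hydride shift from the benzylic CH2 of the C11 ether, giving bicyclic alcohol A4 with the exocyclic methylene in place. It builds both rings, all four stereocentres and the C4 methylene in one operation, which is clearly better step economy than the chosen route. Against it, C9–C10 must form by attack of a tetrasubstituted alkene on a tertiary cation, and the tertiary C8 cation must wait for a six-membered hydride transfer while proton loss from C7 or the C8 methyl competes. The tetrasubstituted (Z)-alkene of A3 is itself a stereochemical problem, and absolute control would need a chiral catalyst with little precedent for such a termination. A4 would also still require oxidation, arylation and deoxygenation at neopentyl C11 with the acid-sensitive alkene already present. The chosen route is longer, but each stereocentre is tied to a well-understood control element and the alkene comes last.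

Alternative 3: Ring B is cut at C8–C9 and C5–C10, with buta-1,3-diene A5 and 2,3-dimethylmaleic anhydride A6 giving the meso cis-anhydride A7. The two quaternary carbons with cis methyls come from two commodity chemicals with no selectivity question, and desymmetrisation of meso anhydrides is established. For the C9–C10 pair alone this is more secure than the chosen cycloaddition, although a tetrasubstituted dienophile also needs forcing conditions. Against it, A7 contains only ring B and two of the four stereocentres. The C8 methyl and the C5 centre must be introduced at allylic methylenes with little bias, ring A must be annulated from one anhydride carbonyl, and both carboxyl carbons need deep reduction (one to the C11 methylene, one to C1). The step count would be far higher. The chosen strategy brings ring A in ready-made, and the cycloaddition sets C8 together with C9 and C10.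

Key step: step 5

Remark on the chemistry: the C11 carbinol centre created in step 7 is removed in step 10, so compounds 11, 12 and 13 are carried as mixtures of C11 epimers and their SMILES leave C11 undefined.

## Route

Step 1
Reactants: 1 3-methylcyclohex-2-en-1-one
Product: 2 2-iodo-3-methylcyclohex-2-en-1-one
Conditions: I2, pyridine, CH2Cl2, 0 °C → rt
Reagents that add atoms: iodine, II
Why: Pyridine-mediated α-iodination of an enone (conjugate addition of pyridine, iodination of the enolate, E1cB loss of pyridine); the iodine lands on the carbon that becomes C5.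

Step 2
Reactants: 2 2-iodo-3-methylcyclohex-2-en-1-one
Product: 3 (1S)-2-iodo-3-methylcyclohex-2-en-1-ol
Conditions: (R)-2-methyl-CBS-oxazaborolidine (cat.), BH3·SMe2, THF, −20 °C
Reagents that add atoms: none
Why: Corey–Bakshi–Shibata reduction; the α-iodoalkenyl flank acts as the large group and the methylene flank as the small one, so the (R)-catalyst should deliver hydride to give the (S)-carbinol, the future C4.

Step 3
Reactants: 3 (1S)-2-iodo-3-methylcyclohex-2-en-1-ol
Product: 4 tert-butyl{[(1S)-2-iodo-3-methylcyclohex-2-en-1-yl]oxy}dimethylsilane
Conditions: TBSCl, imidazole, DMF, rt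
Reagents that add atoms: tert-butyldimethylsilyl chloride, CC(C)(C)[Si](C)(C)Cl
Why: Standard silylation of a secondary allylic alcohol; the TBS group is bulky enough to shield one diene face and should survive an aluminium Lewis acid at low temperature.

Step 4
Reactants: 4 tert-butyl{[(1S)-2-iodo-3-methylcyclohex-2-en-1-yl]oxy}dimethylsilane
Product: 5 tert-butyl{[(1S)-2-ethenyl-3-methylcyclohex-2-en-1-yl]oxy}dimethylsilane
Conditions: CH2=CHSnBu3, Pd(PPh3)4 (cat.), CuI (cat.), CsF, DMF, 45 °C
Reagents that add atoms: tributyl(vinyl)stannane, C=C[Sn](CCCC)(CCCC)CCCC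
Why: Stille coupling of an alkenyl iodide under zerovalent palladium catalysis; CuI and fluoride accelerate transmetalation at the fully substituted carbon, and the C4 stereocentre is not involved.

Step 5
Reactants: 5 tert-butyl{[(1S)-2-ethenyl-3-methylcyclohex-2-en-1-yl]oxy}dimethylsilane; 6 (2E)-2-methylbut-2-enal
Product: 7 (1R,2S,5S,8aS)-5-{[tert-butyl(dimethyl)silyl]oxy}-1,2,8a-trimethyl-1,2,3,5,6,7,8,8a-octahydronaphthalene-1-carbaldehyde
Conditions: 6 (3 equiv) precomplexed with EtAlCl2 (3 equiv), CH2Cl2, −78 → −30 °C
Reagents that add atoms: none
Why: Lewis-acid-promoted Diels–Alder reaction of normal electron demand between a 1-vinylcyclohexene-type diene and an α-methyl enal, a known reaction type; EtAlCl2 on the formyl oxygen lowers the LUMO of 6 and enlarges its coefficient at the β-carbon C8. The cycloaddition is concerted but asynchronous: C7–C8 forms ahead of C9–C10 because the unsubstituted terminus C7 has the larger HOMO coefficient and the developing positive charge is best carried by the fully substituted C10, which fixes the regiochemistry that joins the two quaternary carbons. Ring B is closed in this one suprafacial [4+2] event, an annulation onto ring A in which both sigma bonds form on the same face of each partner. For C8 against C9, the E geometry of 6 is transferred stereospecifically, so the two methyls end up cis. For C9 against C10, the complexed formyl group lies endo under C5–C6, which places C11 anti and the C9 methyl syn to the C10 methyl (the inside substituent of the diene terminus). For the absolute sense, A(1,2) strain with the vinyl group holds the C4 silyloxy group pseudoaxial, so the dienophile adds to the face anti to it and the single CBS-derived centre dictates C8, C9 and C10. The step thus needs regio-, endo- and facial selectivity, secured in turn by the substitution pattern of the diene, the Lewis-acid-bound formyl group and the C4 silyl ether; excess dienophile at low temperature is used because the C10 methyl disfavours the s-cis conformer.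

Step 6
Reactants: 8 methyl 4-hydroxy-3-iodobenzoate
Product: 9 methyl 3-iodo-4-(methoxymethoxy)benzoate
Conditions: MOMCl, iPr2NEt, CH2Cl2, 0 °C → rt
Reagents that add atoms: chloromethyl methyl ether, COCCl
Why: O-alkylation of an acidic phenol; the acetal ether tolerates the organomagnesium, radical and olefination steps and can be removed without Brønsted acid.

Step 7
Reactants: 9 methyl 3-iodo-4-(methoxymethoxy)benzoate; 7 (1R,2S,5S,8aS)-5-{[tert-butyl(dimethyl)silyl]oxy}-1,2,8a-trimethyl-1,2,3,5,6,7,8,8a-octahydronaphthalene-1-carbaldehyde
Product: 11 methyl 3-{[(1R,2S,5S,8aS)-5-{[tert-butyl(dimethyl)silyl]oxy}-1,2,8a-trimethyl-1,2,3,5,6,7,8,8a-octahydronaphthalen-1-yl](hydroxy)methyl}-4-(methoxymethoxy)benzoate (C11 epimers), via arylmagnesium chloride 10 (not isolated)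
Conditions: 9 (2.5 equiv), iPrMgCl·LiCl (2.4 equiv), THF, −40 °C; then 7, −40 → 0 °C; aq. NH4Cl
Reagents that add atoms: none
Why: Iodine–magnesium exchange at −40 °C gives an ester-tolerant aryl Grignard reagent that adds to the aldehyde, which cannot enolise because C9 is quaternary; a slight deficit of iPrMgCl avoids competing reduction, and the C11 configuration is immaterial.

Step 8
Reactants: 11 methyl 3-{[(1R,2S,5S,8aS)-5-{[tert-butyl(dimethyl)silyl]oxy}-1,2,8a-trimethyl-1,2,3,5,6,7,8,8a-octahydronaphthalen-1-yl](hydroxy)methyl}-4-(methoxymethoxy)benzoate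
Product: 12 methyl 3-{[(1R,2S,4aR,5S,8aS)-5-{[tert-butyl(dimethyl)silyl]oxy}-1,2,8a-trimethyldecahydronaphthalen-1-yl](hydroxy)methyl}-4-(methoxymethoxy)benzoate (C11 epimers)
Conditions: [Ir(cod)(py)(PCy3)]PF6 (cat.), H2 (1–5 bar), CH2Cl2, rt
Reagents that add atoms: none
Why: Hydroxyl-directed homogeneous hydrogenation with a cationic monovalent iridium complex; the C11 hydroxyl on the α-face binds the metal under C5 and both hydrogens are delivered there, giving H-5 anti to the C10 methyl (trans fusion). The β-face is in any case blocked by the C10 methyl and the C4 silyloxy group.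

Step 9
Reactants: 12 methyl 3-{[(1R,2S,4aR,5S,8aS)-5-{[tert-butyl(dimethyl)silyl]oxy}-1,2,8a-trimethyldecahydronaphthalen-1-yl](hydroxy)methyl}-4-(methoxymethoxy)benzoate
Product: 13 methyl 3-{[(1R,2S,4aR,5S,8aS)-5-{[tert-butyl(dimethyl)silyl]oxy}-1,2,8a-trimethyldecahydronaphthalen-1-yl]{[(methylsulfanyl)carbonothioyl]oxy}methyl}-4-(methoxymethoxy)benzoate (C11 epimers)
Conditions: NaH, imidazole (cat.), CS2, THF, 0 °C → rt; then MeI
Reagents that add atoms: carbon disulfide, S=C=S; iodomethane, CI
Why: Xanthate formation from the alkoxide, the method of choice for hindered alcohols; C9 carries no hydrogen, so Chugaev elimination is impossible.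

Step 10
Reactants: 13 methyl 3-{[(1R,2S,4aR,5S,8aS)-5-{[tert-butyl(dimethyl)silyl]oxy}-1,2,8a-trimethyldecahydronaphthalen-1-yl]{[(methylsulfanyl)carbonothioyl]oxy}methyl}-4-(methoxymethoxy)benzoate
Product: 14 methyl 3-{[(1R,2S,4aR,5S,8aS)-5-{[tert-butyl(dimethyl)silyl]oxy}-1,2,8a-trimethyldecahydronaphthalen-1-yl]methyl}-4-(methoxymethoxy)benzoate
Conditions: Bu3SnH, AIBN (cat.), toluene, 110 °C
Reagents that add atoms: none
Why: Barton–McCombie deoxygenation; fragmentation gives a stabilised benzylic radical that is reduced by the stannane, and the absence of cationic intermediates rules out a 1,2-shift from quaternary C9.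

Step 11
Reactants: 14 methyl 3-{[(1R,2S,4aR,5S,8aS)-5-{[tert-butyl(dimethyl)silyl]oxy}-1,2,8a-trimethyldecahydronaphthalen-1-yl]methyl}-4-(methoxymethoxy)benzoate
Product: 15 methyl 3-{[(1R,2S,4aR,5S,8aS)-5-hydroxy-1,2,8a-trimethyldecahydronaphthalen-1-yl]methyl}-4-(methoxymethoxy)benzoate
Conditions: HF·pyridine, pyridine, THF, 0 °C → rt
Reagents that add atoms: none
Why: Fluoride-driven desilylation; HF is small enough to reach the axial silyl ether that is syn to the C10 methyl, and the pyridine buffer should spare the aryl acetal ether and the methyl ester.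

Step 12
Reactants: 15 methyl 3-{[(1R,2S,4aR,5S,8aS)-5-hydroxy-1,2,8a-trimethyldecahydronaphthalen-1-yl]methyl}-4-(methoxymethoxy)benzoate
Product: 16 methyl 4-(methoxymethoxy)-3-{[(1R,2S,4aR,8aS)-1,2,8a-trimethyl-5-oxodecahydronaphthalen-1-yl]methyl}benzoate
Conditions: Dess–Martin periodinane, CH2Cl2, rt
Reagents that add atoms: none
Why: Dess–Martin oxidation of a secondary alcohol under neutral, non-enolising conditions, so that C5, now α to the carbonyl, should keep its configuration.

Step 13
Reactants: 16 methyl 4-(methoxymethoxy)-3-{[(1R,2S,4aR,8aS)-1,2,8a-trimethyl-5-oxodecahydronaphthalen-1-yl]methyl}benzoate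
Product: 17 methyl 4-(methoxymethoxy)-3-{[(1R,2S,4aS,8aS)-1,2,8a-trimethyl-5-methylidenedecahydronaphthalen-1-yl]methyl}benzoate
Conditions: Zn, CH2Br2, TiCl4, THF, −40 → 5 °C; then 16, CH2Cl2, rt
Reagents that add atoms: dibromomethane, BrCBr
Why: Lombardo (Takai–Lombardo) methylenation; the non-basic gem-dimetallic reagent converts hindered, enolisable ketones without α-epimerisation and leaves esters untouched, so H-5 and the benzoate should survive.

Step 14
Reactants: 17 methyl 4-(methoxymethoxy)-3-{[(1R,2S,4aS,8aS)-1,2,8a-trimethyl-5-methylidenedecahydronaphthalen-1-yl]methyl}benzoate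
Product: 18 methyl 4-hydroxy-3-{[(1R,2S,4aS,8aS)-1,2,8a-trimethyl-5-methylidenedecahydronaphthalen-1-yl]methyl}benzoate
Conditions: TMSOTf, 2,2′-bipyridyl, MeCN, 0 °C → rt; then H2O
Reagents that add atoms: none
Why: Cleavage of an aryl methoxymethyl ether by a silyl triflate buffered with 2,2′-bipyridyl: the acetal is converted to the aryl silyl ether, which is hydrolysed on work-up. No free Brønsted acid is present, so the C4 methylene should not be protonated.

## Compound list

1 | 3-methylcyclohex-2-en-1-one | CC1=CC(=O)CCC1 | starting material
2 | 2-iodo-3-methylcyclohex-2-en-1-one | CC1=C(I)C(=O)CCC1 | intermediate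
3 | (1S)-2-iodo-3-methylcyclohex-2-en-1-ol | CC1=C(I)[C@@H](O)CCC1 | intermediate
4 | tert-butyl{[(1S)-2-iodo-3-methylcyclohex-2-en-1-yl]oxy}dimethylsilane | CC1=C(I)[C@@H](O[Si](C)(C)C(C)(C)C)CCC1 | intermediate
5 | tert-butyl{[(1S)-2-ethenyl-3-methylcyclohex-2-en-1-yl]oxy}dimethylsilane | C=CC1=C(C)CCC[C@@H]1O[Si](C)(C)C(C)(C)C | intermediate
6 | (2E)-2-methylbut-2-enal | C/C=C(\C)C=O | starting material
7 | (1R,2S,5S,8aS)-5-{[tert-butyl(dimethyl)silyl]oxy}-1,2,8a-trimethyl-1,2,3,5,6,7,8,8a-octahydronaphthalene-1-carbaldehyde | CC(C)(C)[Si](C)(C)O[C@H]1CCC[C@@]2(C)C1=CC[C@H](C)[C@@]2(C)C=O | intermediate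
8 | methyl 4-hydroxy-3-iodobenzoate | COC(=O)c1ccc(O)c(I)c1 | starting material
9 | methyl 3-iodo-4-(methoxymethoxy)benzoate | COCOc1ccc(C(=O)OC)cc1I | intermediate
10 | [5-(methoxycarbonyl)-2-(methoxymethoxy)phenyl]magnesium chloride | COCOc1ccc(C(=O)OC)cc1[Mg]Cl | intermediate
11 | methyl 3-{[(1R,2S,5S,8aS)-5-{[tert-butyl(dimethyl)silyl]oxy}-1,2,8a-trimethyl-1,2,3,5,6,7,8,8a-octahydronaphthalen-1-yl](hydroxy)methyl}-4-(methoxymethoxy)benzoate (C11 epimers) | CC(C)(C)[Si](C)(C)O[C@H]1CCC[C@@]2(C)C1=CC[C@H](C)[C@@]2(C)C(O)c1cc(C(=O)OC)ccc1OCOC | intermediate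
12 | methyl 3-{[(1R,2S,4aR,5S,8aS)-5-{[tert-butyl(dimethyl)silyl]oxy}-1,2,8a-trimethyldecahydronaphthalen-1-yl](hydroxy)methyl}-4-(methoxymethoxy)benzoate (C11 epimers) | CC(C)(C)[Si](C)(C)O[C@H]1CCC[C@@]2(C)[C@H]1CC[C@H](C)[C@@]2(C)C(O)c1cc(C(=O)OC)ccc1OCOC | intermediate
13 | methyl 3-{[(1R,2S,4aR,5S,8aS)-5-{[tert-butyl(dimethyl)silyl]oxy}-1,2,8a-trimethyldecahydronaphthalen-1-yl]{[(methylsulfanyl)carbonothioyl]oxy}methyl}-4-(methoxymethoxy)benzoate (C11 epimers) | CC(C)(C)[Si](C)(C)O[C@H]1CCC[C@@]2(C)[C@H]1CC[C@H](C)[C@@]2(C)C(OC(=S)SC)c1cc(C(=O)OC)ccc1OCOC | intermediate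
14 | methyl 3-{[(1R,2S,4aR,5S,8aS)-5-{[tert-butyl(dimethyl)silyl]oxy}-1,2,8a-trimethyldecahydronaphthalen-1-yl]methyl}-4-(methoxymethoxy)benzoate | CC(C)(C)[Si](C)(C)O[C@H]1CCC[C@@]2(C)[C@H]1CC[C@H](C)[C@@]2(C)Cc1cc(C(=O)OC)ccc1OCOC | intermediate
15 | methyl 3-{[(1R,2S,4aR,5S,8aS)-5-hydroxy-1,2,8a-trimethyldecahydronaphthalen-1-yl]methyl}-4-(methoxymethoxy)benzoate | O[C@H]1CCC[C@@]2(C)[C@H]1CC[C@H](C)[C@@]2(C)Cc1cc(C(=O)OC)ccc1OCOC | intermediate
16 | methyl 4-(methoxymethoxy)-3-{[(1R,2S,4aR,8aS)-1,2,8a-trimethyl-5-oxodecahydronaphthalen-1-yl]methyl}benzoate | O=C1CCC[C@@]2(C)[C@H]1CC[C@H](C)[C@@]2(C)Cc1cc(C(=O)OC)ccc1OCOC | intermediate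
17 | methyl 4-(methoxymethoxy)-3-{[(1R,2S,4aS,8aS)-1,2,8a-trimethyl-5-methylidenedecahydronaphthalen-1-yl]methyl}benzoate | C=C1CCC[C@@]2(C)[C@H]1CC[C@H](C)[C@@]2(C)Cc1cc(C(=O)OC)ccc1OCOC | intermediate
18 | methyl 4-hydroxy-3-{[(1R,2S,4aS,8aS)-1,2,8a-trimethyl-5-methylidenedecahydronaphthalen-1-yl]methyl}benzoate | C=C1CCC[C@@]2(C)[C@H]1CC[C@H](C)[C@@]2(C)Cc1cc(C(=O)OC)ccc1O | target

## Step count and least certain steps

Total step count: 14. Longest linear sequence: 13 steps (steps 1–5 and 7–14 from compound 1); step 6 is a one-step side branch.

Key step (step 5). The cycloaddition may be too slow, because the C10 methyl occupies the inside position of the s-cis diene and two quaternary carbons are being joined. While it stalls, the Lewis acid may ionise the allylic silyl ether or oligomerise the diene, and the endo preference of an α-methyl enal may be incomplete, which would erode the C9/C10 relationship. The fallback changes the dienophile from a neutral Lewis-acid complex to a cation: it sets out from 5, and 6 is first converted with ethane-1,2-diol and an acid catalyst into 2-[(2E)-but-2-en-2-yl]-1,3-dioxolane F1. Treating 5 and F1 with catalytic TMSOTf in CH2Cl2 at −78 °C opens the acetal to an alkoxy-substituted allyl cation, a far more reactive 2π partner, which should add across the same diene termini (ionic Diels–Alder reaction of an unsaturated acetal) to give the ethylene acetal of aldehyde 7 F2. Mild transacetalisation (pyridinium p-toluenesulfonate, wet acetone, 50 °C) returns the route to 7.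

Step 7. The addition may be slow at the doubly neopentylic aldehyde, and warming to force it would let the ester-bearing Grignard reagent attack its own ester. The fallback removes the ester from the nucleophile: 4-bromo-2-iodophenol is protected to 4-bromo-2-iodo-1-(methoxymethoxy)benzene F3, selective iodine–lithium exchange (n-BuLi, THF, −78 °C) gives [5-bromo-2-(methoxymethoxy)phenyl]lithium F4, and its addition to 7 gives the bromoarene analogue of carbinol 11 F5. Palladium-catalysed methoxycarbonylation of the aryl bromide (Pd(OAc)2, Xantphos, CO, MeOH, Et3N, 80 °C) then rejoins the route at 11.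

Step 8. Hydrogen uptake may fail at the hindered trisubstituted alkene through deactivation of the iridium catalyst, or the hindered secondary carbinol may bind poorly, so that directing is lost. The fallback sets out from 11 and returns at 12 by a different mechanism: hydrogen-atom-transfer hydrogenation (Mn(dpm)3, PhSiH3, tert-butyl hydroperoxide, isopropanol, rt) generates the tertiary C5 radical, which is insensitive to steric shielding and is quenched axially to give the trans ring fusion. This fallback makes no new compound (F0).

Step 14. Traces of acid during acetal cleavage could protonate the C4 methylene, leading to alkene migration or a cationic shift cascade ending in capture by the freed phenol. The fallback moves the acid step ahead of the alkene. It sets out from 14: methanolic HCl (40 °C) removes both the silyl and the methoxymethyl group to give methyl 4-hydroxy-3-{[(1R,2S,4aR,5S,8aS)-5-hydroxy-1,2,8a-trimethyldecahydronaphthalen-1-yl]methyl}benzoate F6. Selective acetylation of the phenoxide (Ac2O, K2CO3, acetone, 0 °C) gives the aryl acetate alcohol F7, Dess–Martin oxidation gives the aryl acetate ketone F8, and methylenation with Zn/CH2Br2/TiCl4 gives the aryl acetate of the target F9. Methanolysis with K2CO3 in MeOH at 0 °C returns the route at 18 under mildly basic conditions that leave the alkene and the methyl ester alone.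

## Further compounds

F1 | step 5 | 2-[(2E)-but-2-en-2-yl]-1,3-dioxolane | C/C=C(\C)C1OCCO1
F2 | step 5 | ethylene acetal of aldehyde 7, tert-butyl{[(1S,4aS,5R,6S)-5-(1,3-dioxolan-2-yl)-4a,5,6-trimethyl-1,2,3,4,4a,5,6,7-octahydronaphthalen-1-yl]oxy}dimethylsilane (stereocentres as in 7) | CC(C)(C)[Si](C)(C)O[C@H]1CCC[C@@]2(C)C1=CC[C@H](C)[C@@]2(C)C1OCCO1
F3 | step 7 | 4-bromo-2-iodo-1-(methoxymethoxy)benzene | COCOc1ccc(Br)cc1I
F4 | step 7 | [5-bromo-2-(methoxymethoxy)phenyl]lithium | [Li]c1cc(Br)ccc1OCOC
F5 | step 7 | [5-bromo-2-(methoxymethoxy)phenyl][(1R,2S,5S,8aS)-5-{[tert-butyl(dimethyl)silyl]oxy}-1,2,8a-trimethyl-1,2,3,5,6,7,8,8a-octahydronaphthalen-1-yl]methanol (C11 epimers) | CC(C)(C)[Si](C)(C)O[C@H]1CCC[C@@]2(C)C1=CC[C@H](C)[C@@]2(C)C(O)c1cc(Br)ccc1OCOC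
F0 | step 8 | none | none
F6 | step 14 | methyl 4-hydroxy-3-{[(1R,2S,4aR,5S,8aS)-5-hydroxy-1,2,8a-trimethyldecahydronaphthalen-1-yl]methyl}benzoate | O[C@H]1CCC[C@@]2(C)[C@H]1CC[C@H](C)[C@@]2(C)Cc1cc(C(=O)OC)ccc1O
F7 | step 14 | methyl 4-acetoxy-3-{[(1R,2S,4aR,5S,8aS)-5-hydroxy-1,2,8a-trimethyldecahydronaphthalen-1-yl]methyl}benzoate | O[C@H]1CCC[C@@]2(C)[C@H]1CC[C@H](C)[C@@]2(C)Cc1cc(C(=O)OC)ccc1OC(C)=O
F8 | step 14 | methyl 4-acetoxy-3-{[(1R,2S,4aR,8aS)-1,2,8a-trimethyl-5-oxodecahydronaphthalen-1-yl]methyl}benzoate | O=C1CCC[C@@]2(C)[C@H]1CC[C@H](C)[C@@]2(C)Cc1cc(C(=O)OC)ccc1OC(C)=O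
F9 | step 14 | methyl 4-acetoxy-3-{[(1R,2S,4aS,8aS)-1,2,8a-trimethyl-5-methylidenedecahydronaphthalen-1-yl]methyl}benzoate | C=C1CCC[C@@]2(C)[C@H]1CC[C@H](C)[C@@]2(C)Cc1cc(C(=O)OC)ccc1OC(C)=O
A1 | alternative 1 | 8,8-(ethylenedioxy)-4,4a-dimethyl-1-[(1Z)-prop-1-en-1-yl]octahydro-1H-isochromen-3-one (biogenetic H-5 α, C10 methyl β, C6–O α; C9 epimer immaterial) | O1CCOC12CCC[C@@]3(C)[C@H]2[C@H](/C=C\C)OC(=O)C3C
A2 | alternative 1 | (1R,2S,4aR,8aS)-5,5-(ethylenedioxy)-1,2,8a-trimethyl-1,2,4a,5,6,7,8,8a-octahydronaphthalene-1-carboxylic acid | O1CCOC12CCC[C@@]3(C)[C@H]2C=C[C@H](C)[C@@]3(C)C(=O)O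
A3 | alternative 2 | benzyl (2Z,6E)-2,3,7-trimethyldodeca-2,6-dien-11-yn-1-yl ether | C#CCCC/C(C)=C/CC/C(C)=C(/C)COCc1ccccc1
A4 | alternative 2 | [(1R,2S,4aS,8aS)-1,2,8a-trimethyl-5-methylidenedecahydronaphthalen-1-yl]methanol | C=C1CCC[C@@]2(C)[C@H]1CC[C@H](C)[C@@]2(C)CO
A5 | alternative 3 | buta-1,3-diene | C=CC=C
A6 | alternative 3 | 2,3-dimethylmaleic anhydride | CC1=C(C)C(=O)OC1=O
A7 | alternative 3 | cis-1,2-dimethylcyclohex-4-ene-1,2-dicarboxylic anhydride (meso) | C[C@]12CC=CC[C@@]1(C)C(=O)OC2=O
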